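**Assumption:** the target has no stereocentres, and its biaryl axis carries only two ortho substituents (both on one ring), so it is not configurationally stable. The molecule is therefore achiral and no stereocontrol is needed.

## Retrosynthetic overview

1. Final step is removal of two MOM ethers from the catechol; before that, the biaryl bond is cut (Suzuki–Miyaura).
2. Ring A partner: the hindered bromide 1-bromo-2,6-diprenyl-3,4-bis(MOM-oxy)benzene. Ring B partner: a 5-hydroxy-2,2-dimethylchromen-7-yl boronate.
3. Ring A comes from 4,5-dibromocatechol: MOM protection, Br/Mg exchange–prenylation, then lithiation between Br and OMOM–prenylation.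
4. Ring B comes from 5-bromoresorcinol and prenal (chromene annulation), then Miyaura borylation.
5. Ring order: the pyran ring is formed first on the ring B fragment; the two arenes are joined afterwards.

## Route

**Step 1**
Reactants: 1 (4,5-dibromobenzene-1,2-diol); 2 (chloromethyl methyl ether, MOMCl)
Product: 3, 1,2-dibromo-4,5-bis(methoxymethoxy)benzene
Conditions: MOMCl (3 equiv), i-Pr2NEt, CH2Cl2, 0 °C → rt
Reagents that add atoms: MOMCl, COCCl
Why: Simple O-alkylation of both catechol hydroxyls gives base-stable acetal ethers that survive the organometallic steps and later direct ortho-metalation.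

**Step 2**
Reactants: 3; 4 (prenyl bromide, 1-bromo-3-methylbut-2-ene)
Product: 5, 1-bromo-4,5-bis(methoxymethoxy)-2-(3-methylbut-2-en-1-yl)benzene
Conditions: i-PrMgCl·LiCl (1.05 equiv), THF, −15 °C; then CuI (10 mol%), prenyl bromide, −15 °C → rt
Reagents that add atoms: prenyl bromide, CC(C)=CCBr
Why: Mono Br/Mg exchange on the symmetric dibromide (the ortho-bromoaryl Grignard is stable at this temperature, and either bromine gives the same product) followed by Cu-catalysed allylic substitution at the unhindered primary carbon gives the linear prenyl arene.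

**Step 3**
Reactants: 5; 4 (prenyl bromide)
Product: 6, 1-bromo-3,4-bis(methoxymethoxy)-2,6-bis(3-methylbut-2-en-1-yl)benzene
Conditions: LDA (1.2 equiv), THF, −78 °C; CuBr·SMe2 (1.2 equiv), −78 °C; prenyl bromide, −78 → 0 °C
Reagents that add atoms: prenyl bromide, CC(C)=CCBr
Why: Directed ortho-metalation removes the most acidic ring proton (flanked by Br and OMOM); transmetalation to copper at −78 °C suppresses benzyne formation and gives SN2 prenylation at that carbon.

**Step 4**
Reactants: 7 (5-bromobenzene-1,3-diol, 5-bromoresorcinol); 8 (3-methylbut-2-enal, prenal)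
Product: 9, 7-bromo-2,2-dimethyl-2H-chromen-5-ol
Conditions: prenal (1.1 equiv), EDDA (20 mol%), toluene, reflux
Reagents that add atoms: prenal, CC(C)=CC=O
Why: Formal [3+3] chromene annulation (Knoevenagel-type condensation at the carbon between the two hydroxyls, then oxa-6π electrocyclisation), the same regiochemistry as olivetol → cannabichromene; limiting prenal avoids bis-annulation.

**Step 5**
Reactants: 9; 10 (bis(pinacolato)diboron)
Product: 11, 2,2-dimethyl-7-(4,4,5,5-tetramethyl-1,3,2-dioxaborolan-2-yl)-2H-chromen-5-ol
Conditions: B2pin2 (1.2 equiv), PdCl2(dppf) (5 mol%), KOAc, 1,4-dioxane, 90 °C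
Reagents that add atoms: B2pin2, CC1(C)OB(OC1(C)C)B1OC(C)(C)C(C)(C)O1
Why: Miyaura borylation with the weak base KOAc tolerates the free phenol and the chromene alkene and gives the unhindered nucleophilic partner.

**Step 6**
Reactants: 6; 11
Product: 12, 7-[3,4-bis(methoxymethoxy)-2,6-bis(3-methylbut-2-en-1-yl)phenyl]-2,2-dimethyl-2H-chromen-5-ol
Conditions: Pd(OAc)2 (5 mol%), SPhos (10 mol%), K3PO4 (4 equiv), toluene/H2O (10:1), 100 °C
Reagents that add atoms: none
Why: Suzuki–Miyaura coupling with the hindered, electron-rich partner as the electrophile and the unhindered one as the boronate; SPhos is suited to di-ortho-substituted aryl bromides, and the ortho-prenyl groups cannot undergo a favourable Heck cyclisation.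

**Step 7**
Reactants: 12
Product: 13, Clusiachromene D
Conditions: 3 M aq HCl, MeOH (degassed), 40 °C, under Ar; stop at full conversion
Reagents that add atoms: none
Why: Mild acid-catalysed acetal hydrolysis cleaves the catechol MOM ethers; kept mild and short so the ortho-prenyl phenol and chromene are not cyclised or solvolysed.

## Compound list

1 | 4,5-dibromobenzene-1,2-diol | Oc1cc(Br)c(Br)cc1O | starting material
2 | chloromethyl methyl ether (MOMCl) | COCCl | starting material
3 | 1,2-dibromo-4,5-bis(methoxymethoxy)benzene | COCOc1cc(Br)c(Br)cc1OCOC | intermediate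
4 | prenyl bromide (1-bromo-3-methylbut-2-ene) | CC(C)=CCBr | starting material
5 | 1-bromo-4,5-bis(methoxymethoxy)-2-(3-methylbut-2-en-1-yl)benzene | COCOc1cc(Br)c(CC=C(C)C)cc1OCOC | intermediate
6 | 1-bromo-3,4-bis(methoxymethoxy)-2,6-bis(3-methylbut-2-en-1-yl)benzene | COCOc1cc(CC=C(C)C)c(Br)c(CC=C(C)C)c1OCOC | intermediate
7 | 5-bromobenzene-1,3-diol (5-bromoresorcinol) | Oc1cc(O)cc(Br)c1 | starting material
8 | 3-methylbut-2-enal (prenal) | CC(C)=CC=O | starting material
9 | 7-bromo-2,2-dimethyl-2H-chromen-5-ol | CC1(C)C=Cc2c(O)cc(Br)cc2O1 | intermediate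
10 | bis(pinacolato)diboron | CC1(C)OB(OC1(C)C)B1OC(C)(C)C(C)(C)O1 | starting material
11 | 2,2-dimethyl-7-(pinacolatoboryl)-2H-chromen-5-ol | CC1(C)C=Cc2c(O)cc(cc2O1)B1OC(C)(C)C(C)(C)O1 | intermediate
12 | 7-[3,4-bis(methoxymethoxy)-2,6-diprenylphenyl]-2,2-dimethyl-2H-chromen-5-ol | COCOc1cc(CC=C(C)C)c(-c2cc(O)c3C=CC(C)(C)Oc3c2)c(CC=C(C)C)c1OCOC | intermediate
13 | Clusiachromene D | CC(C)=CCc1cc(O)c(O)c(CC=C(C)C)c1-c1cc(O)c2c(c1)OC(C)(C)C=C2 | target

## Summary

**Total steps:** 7 (ring A branch 3 steps, ring B branch 2 steps, coupling, deprotection).

**Longest linear sequence:** 5 steps (1 → 2 → 3 → 6 → 7).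

**Three steps most likely to fail, with fallbacks:**

- **Step 3 (lithiation between Br and OMOM, then prenylation).** Risks are benzyne formation, competing metalation and SN2′ allylation. Fallback: drop the metalation and make ring A as a triflate. Take 3,4-bis(MOM-oxy)phenol (from 3,4-dihydroxybenzaldehyde by MOM protection and Dakin oxidation), dibrominate at both positions ortho to the OH with NBS, do a double Stille prenylation with tributyl(prenyl)stannane, and convert the phenol to the triflate with Tf2O. The triflate goes into the same Suzuki coupling.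
- **Step 7 (acidic MOM removal).** The ortho-prenyl catechol can cyclise to a chroman and the chromene can add solvent. Fallback: carry the catechol as bis-SEM ethers from step 1 (same directing behaviour in step 3) and unmask at the end with fluoride (TBAF/DMPU) instead of acid.
- **Step 4 (chromene annulation regiochemistry).** The 5-bromo-7-hydroxy regioisomer and bis-chromene are possible by-products. Fallback: form the chromene after the biaryl. Borylate 5-bromoresorcinol, couple with 6, then treat the resulting 3,5-dihydroxybiaryl with prenal/EDDA. The bulky 2,6-diprenylaryl group then blocks both flanking positions and forces annulation between the two hydroxyls, while ring A is still MOM-protected.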